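Ring C, the resorcinol ring whose C1 carries the E alkene and whose C3 and C5 carry oxygen, is disconnected to a 4‑oxygenated 6‑styryl‑2‑pyrone and a two‑carbon ketene acetal. One inverse‑demand Diels–Alder reaction, followed by loss of CO2 and Me3SiOH, forms two C–C bonds and the aromatic ring: pyrone C6 and C4 become C1 and C3, the acetal carbon becomes C5. The precursor is the enantiopure (2S,3S)‑benzodioxane with three MOM ethers and an E‑vinyl‑linked 2‑pyrone whose 4‑oxygen is acetylated, not alkylated. This keeps the diene electron‑poor and lets the group leave with the MOM ethers in the last step.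

Key step: step 17

Abbreviation used in names: BDX = the trans (2S,3S)-3-[3,5-dimethoxy-4-(methoxymethoxy)phenyl]-8-(methoxymethoxy)-2-[(methoxymethoxy)methyl]-2,3-dihydro-1,4-benzodioxin-6-yl group.

Step 1
Reactants: 1 4-bromo-2,6-dimethoxyphenol
Product: 2 5-bromo-1,3-dimethoxy-2-(methoxymethoxy)benzene
Conditions: MOMCl, iPr2NEt, CH2Cl2, 0 °C → rt
Reagents that add atoms: chloromethyl methyl ether, COCCl
Why: Williamson-type O-alkylation of the phenol with the reactive chloromethyl ether masks the acidic OH before metalation and installs an acetal that the later acid step removes.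

Step 2
Reactants: 3 methyl (R)-2,2-dimethyl-1,3-dioxolane-4-carboxylate
Product: 4 methyl (2R)-2,3-dihydroxypropanoate
Conditions: Dowex 50W (H+ form), MeOH, rt
Reagents that add atoms: none
Why: Acid-catalysed transacetalisation with methanol frees the 1,2-diol, and the C2 stereocentre is not enolised under these conditions and keeps its R configuration.

Step 3
Reactants: 4 methyl (2R)-2,3-dihydroxypropanoate
Product: 5 methyl (2R)-3-[(tert-butyldimethylsilyl)oxy]-2-hydroxypropanoate
Conditions: TBSCl, imidazole, CH2Cl2, 0 °C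
Reagents that add atoms: tert-butyldimethylsilyl chloride, CC(C)(C)[Si](C)(C)Cl
Why: Silyl ether formation is selective for the unhindered primary hydroxyl, so only the C2 hydroxyl stays free for the Mitsunobu reaction.

Step 4
Reactants: 5 methyl (2R)-3-[(tert-butyldimethylsilyl)oxy]-2-hydroxypropanoate; 6 methyl gallate
Product: 7 methyl 4-{[(2S)-3-[(tert-butyldimethylsilyl)oxy]-1-methoxy-1-oxopropan-2-yl]oxy}-3,5-dihydroxybenzoate
Conditions: PPh3, DIAD, THF, 0 °C → rt
Reagents that add atoms: none
Why: In this Mitsunobu etherification the 4-OH of methyl gallate, para to the ester and the most acidic of the three phenols, should displace the activated α-hydroxy ester oxygen by SN2, so C2 is inverted from R to S and becomes the future C2 of the benzodioxane.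

Step 5
Reactants: 7 methyl 4-{[(2S)-3-[(tert-butyldimethylsilyl)oxy]-1-methoxy-1-oxopropan-2-yl]oxy}-3,5-dihydroxybenzoate
Product: 8 methyl 4-{[(2S)-3-[(tert-butyldimethylsilyl)oxy]-1-methoxy-1-oxopropan-2-yl]oxy}-3,5-bis(methoxymethoxy)benzoate
Conditions: MOMCl, iPr2NEt, CH2Cl2, 0 °C → rt
Reagents that add atoms: chloromethyl methyl ether, COCCl
Why: Acetal-type O-alkylation of both remaining phenols removes acidic protons before the organomagnesium steps and blocks lactonisation onto the neighbouring ester, while the mild amine base leaves the stereocentre alone.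

Step 6
Reactants: 8 methyl 4-{[(2S)-3-[(tert-butyldimethylsilyl)oxy]-1-methoxy-1-oxopropan-2-yl]oxy}-3,5-bis(methoxymethoxy)benzoate
Product: 9 methyl 4-{[(2S)-3-[(tert-butyldimethylsilyl)oxy]-1-[methoxy(methyl)amino]-1-oxopropan-2-yl]oxy}-3,5-bis(methoxymethoxy)benzoate
Conditions: MeNHOMe·HCl, iPrMgCl, THF, −20 °C
Reagents that add atoms: N,O-dimethylhydroxylamine hydrochloride, CNOC.Cl
Why: Weinreb amide formation by aminolysis with the chloromagnesium amide should take place only at the aliphatic α-aryloxy ester, which is far more electrophilic than the electron-rich benzoate, and the low temperature spares the α-stereocentre.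

Step 7
Reactants: 2 5-bromo-1,3-dimethoxy-2-(methoxymethoxy)benzene; 9 methyl 4-{[(2S)-3-[(tert-butyldimethylsilyl)oxy]-1-[methoxy(methyl)amino]-1-oxopropan-2-yl]oxy}-3,5-bis(methoxymethoxy)benzoate
Product: 11 methyl 4-{[(2S)-3-[(tert-butyldimethylsilyl)oxy]-1-[3,5-dimethoxy-4-(methoxymethoxy)phenyl]-1-oxopropan-2-yl]oxy}-3,5-bis(methoxymethoxy)benzoate, via Grignard reagent 10 (not isolated)
Conditions: 2, Mg, THF, 40 °C; then 9, THF, −20 → 0 °C; aq. NH4Cl
Reagents that add atoms: none
Why: Grignard addition to a Weinreb amide stops at the ketone because the chelated tetrahedral adduct survives until work-up, which also shields the α-stereocentre from enolisation, and the methyl benzoate is too unreactive to compete at this temperature.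

Step 8
Reactants: 11 methyl 4-{[(2S)-3-[(tert-butyldimethylsilyl)oxy]-1-[3,5-dimethoxy-4-(methoxymethoxy)phenyl]-1-oxopropan-2-yl]oxy}-3,5-bis(methoxymethoxy)benzoate
Product: 14 methyl (2S,3S)-8-hydroxy-3-(4-hydroxy-3,5-dimethoxyphenyl)-2-(hydroxymethyl)-2,3-dihydro-1,4-benzodioxine-6-carboxylate (trans), via carbinol 12 (not isolated), via pentaol 13 (not isolated)
Conditions: NaBH4, MeOH–THF, 0 °C; then 3 M aq. HCl, 50 °C
Reagents that add atoms: none
Why: Borohydride reduction gives the benzylic carbinol (its configuration does not matter), and the acid then removes the MOM and silyl groups and ionises the 4-hydroxy-3,5-dimethoxybenzylic alcohol to a quinone-methide-like cation that one of the two equivalent ortho phenols captures in a reversible 6-exo ring closure, so the new C3 centre should settle trans to the fixed C2 centre under thermodynamic control, the minor cis isomer being removed by chromatography.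

Step 9
Reactants: 14 methyl (2S,3S)-8-hydroxy-3-(4-hydroxy-3,5-dimethoxyphenyl)-2-(hydroxymethyl)-2,3-dihydro-1,4-benzodioxine-6-carboxylate
Product: 15 methyl (2S,3S)-3-[3,5-dimethoxy-4-(methoxymethoxy)phenyl]-8-(methoxymethoxy)-2-[(methoxymethoxy)methyl]-2,3-dihydro-1,4-benzodioxine-6-carboxylate (BDX–CO2Me)
Conditions: MOMCl, iPr2NEt, CH2Cl2, 0 → 40 °C
Reagents that add atoms: chloromethyl methyl ether, COCCl
Why: Exhaustive acetal-type O-alkylation of the two phenols and the primary alcohol gives base-stable protection for the aldol step that one acid treatment removes at the end.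

Step 10
Reactants: 15 BDX–CO2Me
Product: 16 (BDX)methanol
Conditions: iBu2AlH, CH2Cl2, −78 → 0 °C
Reagents that add atoms: none
Why: Hydride reduction of the aryl ester with excess iBu2AlH should stop cleanly at the benzylic alcohol and leave the acetals untouched.

Step 11
Reactants: 16 (BDX)methanol
Product: 17 BDX-carbaldehyde
Conditions: MnO2, CH2Cl2, rt
Reagents that add atoms: none
Why: MnO2 oxidises the benzylic alcohol selectively to the aldehyde without over-oxidation and without touching the MOM ethers or the benzodioxane methine.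

Step 12
Reactants: 18 4-hydroxy-6-methyl-2H-pyran-2-one
Product: 19 6-methyl-4-(prop-2-en-1-yloxy)-2H-pyran-2-one
Conditions: allyl alcohol, PPh3, DIAD, THF, 0 °C → rt
Reagents that add atoms: allyl alcohol, C=CCO
Why: Mitsunobu O-alkylation of the acidic 4-hydroxyl gives the ether cleanly and avoids the C3-alkylation that competes when allyl halides and base are used.

Step 13
Reactants: 17 BDX-carbaldehyde; 19 6-methyl-4-(prop-2-en-1-yloxy)-2H-pyran-2-one
Product: 23 6-[(E)-2-(BDX)ethenyl]-4-(prop-2-en-1-yloxy)-2H-pyran-2-one, via lithium dienolate 20 (not isolated), via lithium aldolate 21 (not isolated), via mesylate 22 (not isolated)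
Conditions: 19, LiN(SiMe3)2, THF, −78 °C; then 17; then MsCl, −78 → 0 °C; then DBU, rt
Reagents that add atoms: none
Why: Vinylogous aldol addition of the dienolate formed at the 6-methyl group, mesylation of the aldolate and E1cB elimination should give the conjugated alkene as the more stable E isomer, under aprotic conditions that cannot exchange the group on the pyrone oxygen.

Step 14
Reactants: 23 6-[(E)-2-(BDX)ethenyl]-4-(prop-2-en-1-yloxy)-2H-pyran-2-one
Product: 24 6-[(E)-2-(BDX)ethenyl]-4-hydroxy-2H-pyran-2-one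
Conditions: Pd(PPh3)4 (cat.), morpholine, THF, rt; aq. citric acid work-up
Reagents that add atoms: none
Why: In this Tsuji–Trost deallylation the allyl ether of the vinylogous acid ionises readily to a π-allyl palladium complex and the stabilised pyronate, morpholine takes up the allyl group, and the MOM ethers and the styryl alkene are inert.

Step 15
Reactants: 24 6-[(E)-2-(BDX)ethenyl]-4-hydroxy-2H-pyran-2-one
Product: 25 6-[(E)-2-(BDX)ethenyl]-2-oxo-2H-pyran-4-yl acetate
Conditions: Ac2O, pyridine, CH2Cl2, 0 °C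
Reagents that add atoms: acetic anhydride, CC(=O)OC(C)=O
Why: O-Acetylation of the acidic 4-hydroxyl at low temperature without a nucleophilic catalyst gives the enol acetate and avoids acyl migration to C3.

Step 16
Reactants: 26 trimethylsilyl acetate
Product: 28 1,1-bis(trimethylsilyloxy)ethene, via lithium enolate 27 (not isolated)
Conditions: LiN(iPr)2, THF, −78 °C; then Me3SiCl, −78 °C → rt; distillation
Reagents that add atoms: chlorotrimethylsilane, C[Si](C)(C)Cl
Why: Silyl ketene acetal formation by deprotonation of the silyl ester and O-silylation of its lithium enolate gives the bis(silyl) acetal, which is purified by distillation without aqueous contact.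

Step 17
Reactants: 25 6-[(E)-2-(BDX)ethenyl]-2-oxo-2H-pyran-4-yl acetate; 28 1,1-bis(trimethylsilyloxy)ethene
Product: 32 3-[(E)-2-(BDX)ethenyl]-5-hydroxyphenyl acetate, via bicyclic lactone 29 (not isolated), via cyclohexadiene 30 (not isolated), via aryl silyl ether 31 (not isolated)
Conditions: 28 (excess), toluene, sealed tube, 125 °C; then aq. citric acid, THF, rt
Reagents that add atoms: none
Why: The electron-rich ketene acetal should add across the electron-poor diene of the 2-pyrone in an asynchronous [4+2] cycloaddition, its CH2 carbon bonding to pyrone C6 and its acetal carbon to C3, to give the bridged lactone 29; cycloreversion then expels CO2 to give diene 30, 1,2-elimination of Me3SiOH aromatises it to 31, and the aryl silyl ether is hydrolysed on work-up. The closest known reaction type is the inverse-electron-demand Diels–Alder reaction of 2-pyrones with ketene acetals such as 1,1-dimethoxyethene, which gives alkoxyarenes by the same loss of CO2 and alcohol. Ring C is closed by this intermolecular [4+2] annulation, four carbons coming from the pyrone (C3 to C6) and two from the acetal, and both new C–C bonds end up in the arene. No stereocentre is created, since the two transient bridgehead centres vanish on aromatisation, and the (2S,3S) centres and the E alkene lie outside the reacting system. The step needs the regiochemistry that places the two oxygens meta to each other and to the alkene, which follows from pairing the nucleophilic CH2 with C6, the δ-carbon of the unsaturated lactone, and it needs reaction at the ring diene and not at the styryl alkene, which follows because only the pyrone offers a cisoid acceptor-type diene; the acetyl group on the 4-oxygen, a much weaker donor than an alkyl ether, keeps that diene electron-poor.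

Step 18
Reactants: 32 3-[(E)-2-(BDX)ethenyl]-5-hydroxyphenyl acetate
Product: 33 5-[(E)-2-[(2S,3S)-8-hydroxy-3-(4-hydroxy-3,5-dimethoxyphenyl)-2-(hydroxymethyl)-2,3-dihydro-1,4-benzodioxin-6-yl]ethenyl]benzene-1,3-diol
Conditions: 3 M aq. HCl, MeOH–THF, 45 °C
Reagents that add atoms: none
Why: Acid-catalysed acetal exchange with methanol removes the three MOM groups and transesterifies the aryl acetate in one operation, while the cyclic aryl benzyl ether, whose oxygen is a poor site for protonation and whose trans form is the thermodynamic one, should keep both stereocentres and the E alkene is not isomerised.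

Compound list
1 | 4-bromo-2,6-dimethoxyphenol | COc1cc(Br)cc(OC)c1O | starting material
2 | 5-bromo-1,3-dimethoxy-2-(methoxymethoxy)benzene | COCOc1c(OC)cc(Br)cc1OC | intermediate
3 | methyl (R)-2,2-dimethyl-1,3-dioxolane-4-carboxylate | COC(=O)[C@H]1COC(C)(C)O1 | starting material
4 | methyl (2R)-2,3-dihydroxypropanoate | COC(=O)[C@H](O)CO | intermediate
5 | methyl (2R)-3-[(tert-butyldimethylsilyl)oxy]-2-hydroxypropanoate | COC(=O)[C@H](O)CO[Si](C)(C)C(C)(C)C | intermediate
6 | methyl gallate (methyl 3,4,5-trihydroxybenzoate) | COC(=O)c1cc(O)c(O)c(O)c1 | starting material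
7 | methyl 4-{[(2S)-3-[(tert-butyldimethylsilyl)oxy]-1-methoxy-1-oxopropan-2-yl]oxy}-3,5-dihydroxybenzoate | COC(=O)[C@@H](Oc1c(O)cc(cc1O)C(=O)OC)CO[Si](C)(C)C(C)(C)C | intermediate
8 | methyl 4-{[(2S)-3-[(tert-butyldimethylsilyl)oxy]-1-methoxy-1-oxopropan-2-yl]oxy}-3,5-bis(methoxymethoxy)benzoate | COC(=O)[C@@H](Oc1c(OCOC)cc(cc1OCOC)C(=O)OC)CO[Si](C)(C)C(C)(C)C | intermediate
9 | methyl 4-{[(2S)-3-[(tert-butyldimethylsilyl)oxy]-1-[methoxy(methyl)amino]-1-oxopropan-2-yl]oxy}-3,5-bis(methoxymethoxy)benzoate | CON(C)C(=O)[C@@H](Oc1c(OCOC)cc(cc1OCOC)C(=O)OC)CO[Si](C)(C)C(C)(C)C | intermediate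
10 | [3,5-dimethoxy-4-(methoxymethoxy)phenyl]magnesium bromide | COCOc1c(OC)cc([Mg]Br)cc1OC | intermediate
11 | methyl 4-{[(2S)-3-[(tert-butyldimethylsilyl)oxy]-1-[3,5-dimethoxy-4-(methoxymethoxy)phenyl]-1-oxopropan-2-yl]oxy}-3,5-bis(methoxymethoxy)benzoate | COCOc1c(OC)cc(cc1OC)C(=O)[C@@H](Oc1c(OCOC)cc(cc1OCOC)C(=O)OC)CO[Si](C)(C)C(C)(C)C | intermediate
12 | methyl 4-{[(2S)-3-[(tert-butyldimethylsilyl)oxy]-1-[3,5-dimethoxy-4-(methoxymethoxy)phenyl]-1-hydroxypropan-2-yl]oxy}-3,5-bis(methoxymethoxy)benzoate, both C1 epimers | COCOc1c(OC)cc(cc1OC)C(O)[C@@H](Oc1c(OCOC)cc(cc1OCOC)C(=O)OC)CO[Si](C)(C)C(C)(C)C | intermediate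
13 | methyl 4-{[(2S)-1,3-dihydroxy-1-(4-hydroxy-3,5-dimethoxyphenyl)propan-2-yl]oxy}-3,5-dihydroxybenzoate, both C1 epimers | COc1cc(cc(OC)c1O)C(O)[C@@H](Oc1c(O)cc(cc1O)C(=O)OC)CO | intermediate
14 | methyl (2S,3S)-8-hydroxy-3-(4-hydroxy-3,5-dimethoxyphenyl)-2-(hydroxymethyl)-2,3-dihydro-1,4-benzodioxine-6-carboxylate (trans) | COc1cc([C@@H]2Oc3cc(C(=O)OC)cc(O)c3O[C@H]2CO)cc(OC)c1O | intermediate
15 | methyl (2S,3S)-3-[3,5-dimethoxy-4-(methoxymethoxy)phenyl]-8-(methoxymethoxy)-2-[(methoxymethoxy)methyl]-2,3-dihydro-1,4-benzodioxine-6-carboxylate (BDX–CO2Me) | COc1cc([C@@H]2Oc3cc(C(=O)OC)cc(OCOC)c3O[C@H]2COCOC)cc(OC)c1OCOC | intermediate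
16 | (BDX)methanol | COc1cc([C@@H]2Oc3cc(CO)cc(OCOC)c3O[C@H]2COCOC)cc(OC)c1OCOC | intermediate
17 | BDX-carbaldehyde | COc1cc([C@@H]2Oc3cc(C=O)cc(OCOC)c3O[C@H]2COCOC)cc(OC)c1OCOC | intermediate
18 | 4-hydroxy-6-methyl-2H-pyran-2-one | Cc1cc(O)cc(=O)o1 | starting material
19 | 6-methyl-4-(prop-2-en-1-yloxy)-2H-pyran-2-one | Cc1cc(OCC=C)cc(=O)o1 | intermediate
20 | lithium dienolate of 19 (6-methylidene-4-(prop-2-en-1-yloxy)-6H-pyran-2-olate) | [Li]OC1=CC(OCC=C)=CC(=C)O1 | intermediate
21 | lithium 1-(BDX)-2-[2-oxo-4-(prop-2-en-1-yloxy)-2H-pyran-6-yl]ethanolate, both C1 epimers | COc1cc([C@@H]2Oc3cc(C(O[Li])Cc4cc(OCC=C)cc(=O)o4)cc(OCOC)c3O[C@H]2COCOC)cc(OC)c1OCOC | intermediate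
22 | 1-(BDX)-2-[2-oxo-4-(prop-2-en-1-yloxy)-2H-pyran-6-yl]ethyl methanesulfonate, both C1 epimers | COc1cc([C@@H]2Oc3cc(C(OS(C)(=O)=O)Cc4cc(OCC=C)cc(=O)o4)cc(OCOC)c3O[C@H]2COCOC)cc(OC)c1OCOC | intermediate
23 | 6-[(E)-2-(BDX)ethenyl]-4-(prop-2-en-1-yloxy)-2H-pyran-2-one | COc1cc([C@@H]2Oc3cc(/C=C/c4cc(OCC=C)cc(=O)o4)cc(OCOC)c3O[C@H]2COCOC)cc(OC)c1OCOC | intermediate
24 | 6-[(E)-2-(BDX)ethenyl]-4-hydroxy-2H-pyran-2-one | COc1cc([C@@H]2Oc3cc(/C=C/c4cc(O)cc(=O)o4)cc(OCOC)c3O[C@H]2COCOC)cc(OC)c1OCOC | intermediate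
25 | 6-[(E)-2-(BDX)ethenyl]-2-oxo-2H-pyran-4-yl acetate | COc1cc([C@@H]2Oc3cc(/C=C/c4cc(OC(C)=O)cc(=O)o4)cc(OCOC)c3O[C@H]2COCOC)cc(OC)c1OCOC | intermediate
26 | trimethylsilyl acetate | CC(=O)O[Si](C)(C)C | starting material
27 | lithium 1-(trimethylsilyloxy)ethenolate | C=C(O[Li])O[Si](C)(C)C | intermediate
28 | 1,1-bis(trimethylsilyloxy)ethene | C=C(O[Si](C)(C)C)O[Si](C)(C)C | intermediate
29 | 1-[(E)-2-(BDX)ethenyl]-3-oxo-8,8-bis(trimethylsilyloxy)-2-oxabicyclo[2.2.2]oct-5-en-5-yl acetate, bridgehead configuration undefined | COc1cc([C@@H]2Oc3cc(/C=C/C45OC(=O)C(C(OC(C)=O)=C4)C(O[Si](C)(C)C)(O[Si](C)(C)C)C5)cc(OCOC)c3O[C@H]2COCOC)cc(OC)c1OCOC | intermediate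
30 | 5-[(E)-2-(BDX)ethenyl]-3,3-bis(trimethylsilyloxy)cyclohexa-1,5-dien-1-yl acetate | COc1cc([C@@H]2Oc3cc(/C=C/C4=CC(OC(C)=O)=CC(O[Si](C)(C)C)(O[Si](C)(C)C)C4)cc(OCOC)c3O[C@H]2COCOC)cc(OC)c1OCOC | intermediate
31 | 3-[(E)-2-(BDX)ethenyl]-5-(trimethylsilyloxy)phenyl acetate | COc1cc([C@@H]2Oc3cc(/C=C/c4cc(O[Si](C)(C)C)cc(OC(C)=O)c4)cc(OCOC)c3O[C@H]2COCOC)cc(OC)c1OCOC | intermediate
32 | 3-[(E)-2-(BDX)ethenyl]-5-hydroxyphenyl acetate | COc1cc([C@@H]2Oc3cc(/C=C/c4cc(O)cc(OC(C)=O)c4)cc(OCOC)c3O[C@H]2COCOC)cc(OC)c1OCOC | intermediate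
33 | 5-[(E)-2-[(2S,3S)-8-hydroxy-3-(4-hydroxy-3,5-dimethoxyphenyl)-2-(hydroxymethyl)-2,3-dihydro-1,4-benzodioxin-6-yl]ethenyl]benzene-1,3-diol | COc1cc([C@@H]2Oc3cc(/C=C/c4cc(O)cc(O)c4)cc(O)c3O[C@H]2CO)cc(OC)c1O | target

Total step count: 18. Longest linear sequence: 15 steps (3 to 33 through steps 2–11, 13–15, 17 and 18).

Steps most likely to fail

Step 17. The cycloaddition may be too slow for a diene that still carries an oxygen substituent. In that case O-to-C silyl migration of the ketene acetal, or silyl-transfer conjugate addition without ring closure, would outrun ring formation. The fallback abandons the pyrone and brings in ring C as a finished resorcinol unit; it sets out from aldehyde 17 and comes back at target 33. Wittig methylenation of 17 (Ph3PCH3Br, KOtBu, THF) would give the styrene F1. A Heck reaction of F1 with 1-bromo-3,5-bis(methoxymethoxy)benzene F2 (from commercially available 5-bromoresorcinol, MOMCl and iPr2NEt), run with Pd(OAc)2, P(o-tol)3 and Et3N in DMF at 100 °C, would give the E-stilbene with five MOM groups F3. Treatment of F3 under the conditions of step 18 would give 33.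

Step 13. The dienolate may react through its ring carbons, or the aldolate may revert before it is trapped, so that the valuable aldehyde is poorly converted. The fallback builds the pyrone ring onto the aldehyde instead of condensing a finished pyrone; it sets out from 17 and comes back at 24. A Horner–Wadsworth–Emmons reaction of 17 with commercially available diethyl {2-[methoxy(methyl)amino]-2-oxoethyl}phosphonate (NaH, THF) would give the E-configured Weinreb enamide F4. The dianion of methyl acetoacetate (NaH, then n-BuLi, THF) would be acylated by F4 at its terminal carbon to give the 3,5-dioxo ester F5. DBU in warm toluene would then close the 4-hydroxy-2-pyrone with loss of methanol and give 24.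

Step 4. Discrimination between the three phenols may be incomplete, or a second alkylation may follow the first. The fallback differentiates the phenols before the ether is formed; it sets out from 6 and comes back at 7. Benzylation of 6 (BnBr, K2CO3, DMF) would give methyl 3,4,5-tris(benzyloxy)benzoate F6. Lewis-acid cleavage of the central, doubly flanked benzyl ether (AlCl3, PhNMe2, CH2Cl2, 0 °C) would give methyl 3,5-bis(benzyloxy)-4-hydroxybenzoate F7. A Mitsunobu reaction of F7 with 5 under the conditions of step 4 would give the ether F8 with inversion. Hydrogenolysis (H2, Pd/C, EtOAc) would remove both benzyl groups and give 7.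

Further compounds
F1 | step 17 | (2S,3S)-6-ethenyl-3-[3,5-dimethoxy-4-(methoxymethoxy)phenyl]-8-(methoxymethoxy)-2-[(methoxymethoxy)methyl]-2,3-dihydro-1,4-benzodioxine | COc1cc([C@@H]2Oc3cc(C=C)cc(OCOC)c3O[C@H]2COCOC)cc(OC)c1OCOC
F2 | step 17 | 1-bromo-3,5-bis(methoxymethoxy)benzene | COCOc1cc(Br)cc(OCOC)c1
F3 | step 17 | (2S,3S)-6-{(E)-2-[3,5-bis(methoxymethoxy)phenyl]ethenyl}-3-[3,5-dimethoxy-4-(methoxymethoxy)phenyl]-8-(methoxymethoxy)-2-[(methoxymethoxy)methyl]-2,3-dihydro-1,4-benzodioxine | COc1cc([C@@H]2Oc3cc(/C=C/c4cc(OCOC)cc(OCOC)c4)cc(OCOC)c3O[C@H]2COCOC)cc(OC)c1OCOC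
F4 | step 13 | (2E)-3-(BDX)-N-methoxy-N-methylprop-2-enamide | COc1cc([C@@H]2Oc3cc(/C=C/C(=O)N(C)OC)cc(OCOC)c3O[C@H]2COCOC)cc(OC)c1OCOC
F5 | step 13 | methyl (6E)-7-(BDX)-3,5-dioxohept-6-enoate | COc1cc([C@@H]2Oc3cc(/C=C/C(=O)CC(=O)CC(=O)OC)cc(OCOC)c3O[C@H]2COCOC)cc(OC)c1OCOC
F6 | step 4 | methyl 3,4,5-tris(benzyloxy)benzoate | COC(=O)c1cc(OCc2ccccc2)c(OCc2ccccc2)c(OCc2ccccc2)c1
F7 | step 4 | methyl 3,5-bis(benzyloxy)-4-hydroxybenzoate | COC(=O)c1cc(OCc2ccccc2)c(O)c(OCc2ccccc2)c1
F8 | step 4 | methyl 3,5-bis(benzyloxy)-4-{[(2S)-3-[(tert-butyldimethylsilyl)oxy]-1-methoxy-1-oxopropan-2-yl]oxy}benzoate | COC(=O)[C@@H](Oc1c(OCc2ccccc2)cc(cc1OCc1ccccc1)C(=O)OC)CO[Si](C)(C)C(C)(C)C
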